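The synthesis rests on cutting the pyranone ring (ring C) of the 4-hydroxyphenyl flavanone unit across O1–C2 and C3–C4. That ring is a 2-aryl-3-substituted chroman-4-one in which C4 and O1 sit ortho on the phloroglucinol ring A, the pattern of a salicylaldehyde, while C2–C3 is the carbon pair of an aryl alkyne. A rhodium-catalysed alkyne hydroacylation and, in the same flask, a 6-endo oxa-Michael closure therefore join benzyl-protected phloroglucinaldehyde to an enantioenriched 3-(arylethynyl)-2H-chromene that already holds the whole 4-methoxyphenyl unit, and set the 2,3-trans pair. Hydroboration of the chromene C3=C4 bond and oxidation then reveal the 2,3-cis flavanone.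

Key step: step 5

Assumption: locants without primes refer to the 4-methoxyphenyl flavanone unit (unit A) and doubly primed locants to the 4-hydroxyphenyl unit (unit B); the amine catalyst of step 2 is taken to follow its usual face-shielding model, and that of step 5 is defined as the pseudoenantiomer that gives 9.

Step 1
Reactants: 1 2,4,6-trihydroxybenzaldehyde
Product: 2 2,4-bis(benzyloxy)-6-hydroxybenzaldehyde
Conditions: BnBr (2.1 equiv), K2CO3, DMF, 0 °C to rt
Reagents that add atoms: benzyl bromide, BrCc1ccccc1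
Why: Williamson etherification; the 4-OH and one ortho-OH are benzylated, while the remaining ortho-OH is held in a hydrogen bond to the aldehyde and should stay free at two equivalents of halide.

Step 2
Reactants: 2 2,4-bis(benzyloxy)-6-hydroxybenzaldehyde; 3 (E)-3-(4-methoxyphenyl)prop-2-enal
Product: 4 (2R)-5,7-bis(benzyloxy)-2-(4-methoxyphenyl)-2H-chromene-3-carbaldehyde
Conditions: (S)-α,α-diphenylprolinol trimethylsilyl ether (20 mol%), 2-nitrobenzoic acid (20 mol%), 4 Å MS, PhMe, rt
Reagents that add atoms: none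
Why: Amine-catalysed domino oxa-Michael/aldol condensation; the phenol adds to the β-carbon of the iminium ion of 3 on the face left open by the diaryl(silyloxy)methyl group of the (S)-catalyst, which sets C2, and the enamine then closes onto the aldehyde of 2 with loss of water.

Step 3
Reactants: 4 (2R)-5,7-bis(benzyloxy)-2-(4-methoxyphenyl)-2H-chromene-3-carbaldehyde
Product: 5 (2R)-5,7-bis(benzyloxy)-3-ethynyl-2-(4-methoxyphenyl)-2H-chromene
Conditions: TMSCHN2, n-BuLi, THF, −78 °C to rt
Reagents that add atoms: trimethylsilyldiazomethane, C[Si](C)(C)C=[N+]=[N-]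
Why: Colvin rearrangement; the lithiated diazomethane adds to the aldehyde, Peterson-type elimination and loss of N2 give an alkylidene carbene, and 1,2-hydrogen shift gives the terminal enyne at low temperature, which avoids the methanol conjugate addition that enals suffer under Ohira–Bestmann conditions.

Step 4
Reactants: 5 (2R)-5,7-bis(benzyloxy)-3-ethynyl-2-(4-methoxyphenyl)-2H-chromene; 6 1-(benzyloxy)-4-iodobenzene
Product: 7 (2R)-5,7-bis(benzyloxy)-3-{[4-(benzyloxy)phenyl]ethynyl}-2-(4-methoxyphenyl)-2H-chromene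
Conditions: PdCl2(PPh3)2 (3 mol%), CuI (5 mol%), Et3N, THF, rt
Reagents that add atoms: none
Why: Sonogashira coupling of a terminal alkyne with an aryl iodide at room temperature; the C2 stereocentre is not involved.

Step 5
Reactants: 7 (2R)-5,7-bis(benzyloxy)-3-{[4-(benzyloxy)phenyl]ethynyl}-2-(4-methoxyphenyl)-2H-chromene; 2 2,4-bis(benzyloxy)-6-hydroxybenzaldehyde
Product: 9 (2R,3S)-5,7-bis(benzyloxy)-2-[4-(benzyloxy)phenyl]-3-[(2R)-5,7-bis(benzyloxy)-2-(4-methoxyphenyl)-2H-chromen-3-yl]-2,3-dihydro-4H-chromen-4-one, via enone 8 (not isolated)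
Conditions: [RhCl(cod)]2 (5 mol%), 1,1'-bis(diphenylphosphino)ferrocene (10 mol%), Na2CO3 (5 mol%), PhMe, 60 °C; then quinine- or quinidine-derived bifunctional thiourea (20 mol%, whichever delivers the (2R,3S)-chromanone), 0 °C to rt
Reagents that add atoms: none
Why: Chelation-assisted oxidative addition of the aldehyde C–H bond of 2 to monovalent rhodium gives an acyl hydride of trivalent rhodium, syn-hydrometalation of the alkyne of 7 and C–C reductive elimination give (E)-enone 8, and the free ortho-phenol then closes ring C of unit B by 6-endo-trig oxa-Michael addition under thiourea/tertiary-amine catalysis. The closest known reaction type is the tandem rhodium-catalysed hydroacylation of internal alkynes with salicylaldehydes followed by oxa-Michael addition, which delivers trans-2,3-disubstituted chroman-4-ones. The step needs the acyl group on the alkyne carbon that bears the chromenyl group: the 4-benzyloxyphenyl donor polarises the alkyne so that hydride should go to the aryl-bearing carbon and rhodium to the distal carbon, where the adjacent chromene C3=C4 bond can stabilise the alkenylrhodium as an η3-butadienyl species. C2'' is set in the ring closure by the cinchona-derived catalyst, which binds the enone carbonyl by hydrogen bonds and delivers the phenoxide to one enone face (the two pseudoenantiomers serve opposite faces), while the remote C2 centre of the chromene is expected to exert only a small bias. C3'' is set by protonation of the dienol and should equilibrate under the amine to the 2,3-trans arrangement, the thermodynamic outcome for 2-aryl-3-substituted chroman-4-ones. The chromene alkene and the benzyl ethers are inert to the catalyst, and the low temperature of the second stage limits migration of the chromene double bond into conjugation.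

Step 6
Reactants: 9 (2R,3S)-5,7-bis(benzyloxy)-2-[4-(benzyloxy)phenyl]-3-[(2R)-5,7-bis(benzyloxy)-2-(4-methoxyphenyl)-2H-chromen-3-yl]-2,3-dihydro-4H-chromen-4-one
Product: 11 (2S,3R,4R)-5,7-bis(benzyloxy)-3-{(2R,3R)-5,7-bis(benzyloxy)-2-[4-(benzyloxy)phenyl]-4-hydroxychroman-3-yl}-2-(4-methoxyphenyl)chroman-4-ol (both epimers at the carbinol carbon of unit B), via alkylborane 10 (not isolated)
Conditions: BH3·THF (excess), THF, 0 °C to rt; then 30% H2O2, aq NaOAc, 0 °C
Reagents that add atoms: hydrogen peroxide, OO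
Why: Hydroboration–oxidation; borane should add syn across the trisubstituted C3=C4 bond with boron at the less substituted benzylic C4 and from the face anti to the pseudoaxial 2-anisyl group, so the new H-3 is trans to that aryl group and the 2,3-cis relationship results, while the ketone of unit B is reduced at the same time and is restored in step 7.

Step 7
Reactants: 11 (2S,3R,4R)-5,7-bis(benzyloxy)-3-{(2R,3R)-5,7-bis(benzyloxy)-2-[4-(benzyloxy)phenyl]-4-hydroxychroman-3-yl}-2-(4-methoxyphenyl)chroman-4-ol (both epimers at the carbinol carbon of unit B)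
Product: 12 (2S,3S)-5,7-bis(benzyloxy)-3-{(2R,3S)-5,7-bis(benzyloxy)-2-[4-(benzyloxy)phenyl]-4-oxochroman-3-yl}-2-(4-methoxyphenyl)chroman-4-one
Conditions: Dess–Martin periodinane (3 equiv), NaHCO3, CH2Cl2, 0 °C to rt
Reagents that add atoms: none
Why: Dess–Martin oxidation of both secondary benzylic carbinols under buffered, non-basic conditions, which should leave the epimerisable cis C3–H of unit A and the trans C3''–H of unit B untouched.

Step 8
Reactants: 12 (2S,3S)-5,7-bis(benzyloxy)-3-{(2R,3S)-5,7-bis(benzyloxy)-2-[4-(benzyloxy)phenyl]-4-oxochroman-3-yl}-2-(4-methoxyphenyl)chroman-4-one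
Product: 13 (2S,3S)-3-[(2R,3S)-5,7-dihydroxy-2-(4-hydroxyphenyl)-4-oxochroman-3-yl]-5,7-dihydroxy-2-(4-methoxyphenyl)chroman-4-one
Conditions: H2 (1 atm), 10% Pd/C, EtOAc/MeOH, rt
Reagents that add atoms: none
Why: Hydrogenolysis of the five benzyl ethers under neutral conditions, which keeps the aryl methyl ether and should not enolise the cis-configured ketone.

Compound list
1 | 2,4,6-trihydroxybenzaldehyde | O=Cc1c(O)cc(O)cc1O | starting material
2 | 2,4-bis(benzyloxy)-6-hydroxybenzaldehyde | O=Cc1c(O)cc(OCc2ccccc2)cc1OCc1ccccc1 | intermediate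
3 | (E)-3-(4-methoxyphenyl)prop-2-enal | COc1ccc(/C=C/C=O)cc1 | starting material
4 | (2R)-5,7-bis(benzyloxy)-2-(4-methoxyphenyl)-2H-chromene-3-carbaldehyde | COc1ccc([C@H]2Oc3cc(OCc4ccccc4)cc(OCc4ccccc4)c3C=C2C=O)cc1 | intermediate
5 | (2R)-5,7-bis(benzyloxy)-3-ethynyl-2-(4-methoxyphenyl)-2H-chromene | COc1ccc([C@H]2Oc3cc(OCc4ccccc4)cc(OCc4ccccc4)c3C=C2C#C)cc1 | intermediate
6 | 1-(benzyloxy)-4-iodobenzene | Ic1ccc(OCc2ccccc2)cc1 | starting material
7 | (2R)-5,7-bis(benzyloxy)-3-{[4-(benzyloxy)phenyl]ethynyl}-2-(4-methoxyphenyl)-2H-chromene | COc1ccc([C@H]2Oc3cc(OCc4ccccc4)cc(OCc4ccccc4)c3C=C2C#Cc2ccc(OCc3ccccc3)cc2)cc1 | intermediate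
8 | (2E)-1-[2,4-bis(benzyloxy)-6-hydroxyphenyl]-3-[4-(benzyloxy)phenyl]-2-[(2R)-5,7-bis(benzyloxy)-2-(4-methoxyphenyl)-2H-chromen-3-yl]prop-2-en-1-one (enone, not isolated) | COc1ccc([C@H]2Oc3cc(OCc4ccccc4)cc(OCc4ccccc4)c3C=C2/C(=C\c2ccc(OCc3ccccc3)cc2)C(=O)c2c(O)cc(OCc3ccccc3)cc2OCc2ccccc2)cc1 | intermediate
9 | (2R,3S)-5,7-bis(benzyloxy)-2-[4-(benzyloxy)phenyl]-3-[(2R)-5,7-bis(benzyloxy)-2-(4-methoxyphenyl)-2H-chromen-3-yl]-2,3-dihydro-4H-chromen-4-one | COc1ccc([C@H]2Oc3cc(OCc4ccccc4)cc(OCc4ccccc4)c3C=C2[C@@H]2C(=O)c3c(OCc4ccccc4)cc(OCc4ccccc4)cc3O[C@H]2c2ccc(OCc3ccccc3)cc2)cc1 | intermediate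
10 | alkylborane of 9 with BH2 on C4 of unit A (cis to H-3) and the unit B ketone reduced to its O-BH2 alkoxyborane (not isolated) | COc1ccc([C@H]2Oc3cc(OCc4ccccc4)cc(OCc4ccccc4)c3[C@H](B)[C@H]2[C@@H]2C(OB)c3c(OCc4ccccc4)cc(OCc4ccccc4)cc3O[C@H]2c2ccc(OCc3ccccc3)cc2)cc1 | intermediate
11 | (2S,3R,4R)-5,7-bis(benzyloxy)-3-{(2R,3R)-5,7-bis(benzyloxy)-2-[4-(benzyloxy)phenyl]-4-hydroxychroman-3-yl}-2-(4-methoxyphenyl)chroman-4-ol (both epimers at the carbinol carbon of unit B) | COc1ccc([C@H]2Oc3cc(OCc4ccccc4)cc(OCc4ccccc4)c3[C@H](O)[C@H]2[C@@H]2C(O)c3c(OCc4ccccc4)cc(OCc4ccccc4)cc3O[C@H]2c2ccc(OCc3ccccc3)cc2)cc1 | intermediate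
12 | (2S,3S)-5,7-bis(benzyloxy)-3-{(2R,3S)-5,7-bis(benzyloxy)-2-[4-(benzyloxy)phenyl]-4-oxochroman-3-yl}-2-(4-methoxyphenyl)chroman-4-one | COc1ccc([C@H]2Oc3cc(OCc4ccccc4)cc(OCc4ccccc4)c3C(=O)[C@H]2[C@@H]2C(=O)c3c(OCc4ccccc4)cc(OCc4ccccc4)cc3O[C@H]2c2ccc(OCc3ccccc3)cc2)cc1 | intermediate
13 | (2S,3S)-3-[(2R,3S)-5,7-dihydroxy-2-(4-hydroxyphenyl)-4-oxochroman-3-yl]-5,7-dihydroxy-2-(4-methoxyphenyl)chroman-4-one | COc1ccc([C@H]2Oc3cc(O)cc(O)c3C(=O)[C@H]2[C@@H]2C(=O)c3c(O)cc(O)cc3O[C@H]2c2ccc(O)cc2)cc1 | target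

Total step count: 8. Longest linear sequence: 8 steps (1 to 13).

Steps most likely to fail

Step 5. The hydrometalation may deliver the acyl group to the aryl-bearing alkyne carbon, since the chromenyl side is the more hindered one. The ring closure may show poor facial selectivity, the chromene double bond may migrate into conjugation with the new ketone under the amine, and the 2H-chromene may racemise by thermal ring opening at the temperature of the rhodium stage. The fallback sets out from 4 (with 2) and comes back at 9; it makes the acyl–C3'' bond by dithiane alkylation and the C2''=C3'' bond by condensation. Luche reduction of 4 (NaBH4, CeCl3·7H2O, MeOH, 0 °C) should give the allylic alcohol F1, and Appel bromination (CBr4, PPh3, CH2Cl2) the allylic bromide F2. Aldehyde 2 and propane-1,3-dithiol (BF3·OEt2, CH2Cl2, 0 °C) give the dithiane F3, whose dianion (n-BuLi, 2 equiv, THF, −78 °C) is alkylated by F2 to the alkylated dithiane F4. Cleavage with MeI and CaCO3 in aqueous MeCN releases the 2-hydroxyaryl ketone F5. Knoevenagel condensation of F5 with 4-(benzyloxy)benzaldehyde (piperidinium acetate, PhMe, reflux) gives enone 8 with unambiguous regiochemistry, and 8 is closed to 9 by the thiourea stage of step 5. If facial selectivity remains poor, the two trans diastereomers are separated at 9 and the unwanted one is returned to 8 by base-mediated ring opening.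

Step 6. Boron may add to C3 instead of C4 or from the face syn to the anisyl ring, and the hindered trisubstituted alkene may react incompletely. The fallback sets out from 9 and comes back at 12. Mukaiyama hydration by hydrogen-atom transfer (Mn(dpm)3 cat., PhSiH3, O2, i-PrOH/CH2Cl2, 0 °C) should deliver hydrogen to C3 anti to the anisyl group and oxygen to the benzylic C4 radical. This gives the mono-carbinol F6 with the ketone of unit B untouched, and Dess–Martin oxidation of F6 gives 12.

Step 2. The aldol closure onto the hindered, electron-rich aldehyde may be slow, so that the reversible oxa-Michael addition erodes the enantiomeric purity. The fallback sets out from 2 and 3 and comes back at 4. The same condensation run with an achiral base (K2CO3, 1,4-dioxane, reflux) gives the racemic aldehyde F7. Preparative chromatography on a chiral stationary phase resolves it into 4 and the (S)-enantiomer F8, which is discarded.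

Further compounds
F1 | step 5 | [(2R)-5,7-bis(benzyloxy)-2-(4-methoxyphenyl)-2H-chromen-3-yl]methanol | COc1ccc([C@H]2Oc3cc(OCc4ccccc4)cc(OCc4ccccc4)c3C=C2CO)cc1
F2 | step 5 | (2R)-5,7-bis(benzyloxy)-3-(bromomethyl)-2-(4-methoxyphenyl)-2H-chromene | COc1ccc([C@H]2Oc3cc(OCc4ccccc4)cc(OCc4ccccc4)c3C=C2CBr)cc1
F3 | step 5 | 3,5-bis(benzyloxy)-2-(1,3-dithian-2-yl)phenol | Oc1cc(OCc2ccccc2)cc(OCc2ccccc2)c1C1SCCCS1
F4 | step 5 | 3,5-bis(benzyloxy)-2-(2-{[(2S)-5,7-bis(benzyloxy)-2-(4-methoxyphenyl)-2H-chromen-3-yl]methyl}-1,3-dithian-2-yl)phenol | COc1ccc([C@H]2Oc3cc(OCc4ccccc4)cc(OCc4ccccc4)c3C=C2CC2(SCCCS2)c2c(O)cc(OCc3ccccc3)cc2OCc2ccccc2)cc1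
F5 | step 5 | 1-[2,4-bis(benzyloxy)-6-hydroxyphenyl]-2-[(2S)-5,7-bis(benzyloxy)-2-(4-methoxyphenyl)-2H-chromen-3-yl]ethan-1-one | COc1ccc([C@H]2Oc3cc(OCc4ccccc4)cc(OCc4ccccc4)c3C=C2CC(=O)c2c(O)cc(OCc3ccccc3)cc2OCc2ccccc2)cc1
F6 | step 6 | (2R,3S)-5,7-bis(benzyloxy)-2-[4-(benzyloxy)phenyl]-3-[(2S,3R)-5,7-bis(benzyloxy)-4-hydroxy-2-(4-methoxyphenyl)chroman-3-yl]chroman-4-one (both epimers at the carbinol carbon) | COc1ccc([C@H]2Oc3cc(OCc4ccccc4)cc(OCc4ccccc4)c3C(O)[C@H]2[C@@H]2C(=O)c3c(OCc4ccccc4)cc(OCc4ccccc4)cc3O[C@H]2c2ccc(OCc3ccccc3)cc2)cc1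
F7 | step 2 | racemic 5,7-bis(benzyloxy)-2-(4-methoxyphenyl)-2H-chromene-3-carbaldehyde | COc1ccc(C2Oc3cc(OCc4ccccc4)cc(OCc4ccccc4)c3C=C2C=O)cc1
F8 | step 2 | (2S)-5,7-bis(benzyloxy)-2-(4-methoxyphenyl)-2H-chromene-3-carbaldehyde | COc1ccc([C@@H]2Oc3cc(OCc4ccccc4)cc(OCc4ccccc4)c3C=C2C=O)cc1
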